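**Retrosynthetic overview**
- Target 15 ← desilylation of 14 ← B-alkyl Suzuki disconnection of the bridge CH2–aryl bond: the alkylborane from 5-vinylchromene 10 plus silyl-protected 4-bromophenol 12 (ring C is bought).
- 10 ← methylenation of 5-formylchromene 9; the formyl carbon becomes the bridge carbon on C5.
- Ring B of 9 ← aryl 1,1-dimethylpropargyl ether 5 by disconnecting C4a–C4 and O1–C2 (propargyl Claisen, 1,5-hydrogen shift, oxa-6π closure). Ring A is bought as 3,5-dihydroxybenzaldehyde 1, so ring B is the only ring formed.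
- Feature: C4a of ring A is ortho to C5 (formyl, later the bridge) and para to C7 (prenyloxy oxygen), so both meta substituents of the O1 ether direct the rearrangement to this one carbon.
- 5 ← 1 by mono-O-prenylation, then copper-catalysed O-propargylation.

Key step: step 3

Remark: the target has no stereocentre and its ring alkene C3=C4 is cis by ring constraint, so no stereocontrol is planned.

**Step 1**
Reactants: 1 3,5-dihydroxybenzaldehyde; 2 1-bromo-3-methylbut-2-ene
Product: 3 3-hydroxy-5-(3-methylbut-2-enyloxy)benzaldehyde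
Conditions: 2 (0.95 equiv, slow addition), K2CO3 (1.0 equiv), DMF, 0 °C → rt; chromatography, recovered 1 recycled
Reagents that add atoms: none
Why: Williamson O-alkylation of one of two equivalent phenols with a sub-stoichiometric allylic bromide should give mainly the mono-ether, which is separable from the bis-ether and unreacted diol.

**Step 2**
Reactants: 3 3-hydroxy-5-(3-methylbut-2-enyloxy)benzaldehyde; 4 3-chloro-3-methylbut-1-yne
Product: 5 3-(2-methylbut-3-yn-2-yloxy)-5-(3-methylbut-2-enyloxy)benzaldehyde
Conditions: 4 (1.3 equiv), DBU (1.4 equiv), CuCl2·2H2O (1 mol%), MeCN, 0 °C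
Reagents that add atoms: none
Why: Copper-catalysed propargylic etherification of a phenol with a tertiary propargylic chloride (through a copper acetylide/allenylidene-type electrophile) works best with electron-poor phenols such as this formyl-substituted one and leaves the aldehyde and prenyl ether untouched.

**Step 3**
Reactants: 5 3-(2-methylbut-3-yn-2-yloxy)-5-(3-methylbut-2-enyloxy)benzaldehyde
Product: 9 2,2-dimethyl-7-(3-methylbut-2-enyloxy)-2H-chromene-5-carbaldehyde, via allenyl cyclohexadienone 6 (not isolated), via ortho-allenylphenol 7 (not isolated), via ortho-quinone methide 8 (not isolated)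
Conditions: o-xylene (0.05 M), 140 °C, argon; chromatography to remove the minor regioisomer
Reagents that add atoms: none
Why: Heating should start the aromatic propargyl Claisen rearrangement, a [3,3] shift that joins the alkyne terminus to C4a (the net new C4a–C4 bond) and gives allenyl dienone 6, which tautomerises to ortho-allenylphenol 7. A 1,5-hydrogen shift from the phenol to the central allene carbon should then give the Z-configured ortho-quinone methide 8, a 1-oxatriene whose thermal disrotatory oxa-6π electrocyclisation re-forms O1–C2 and closes ring B. The closest known reaction type is the thermal conversion of aryl 1,1-dimethylpropargyl ethers into 2,2-dimethyl-2H-chromenes. No stereocentre is created, and the cyclic transition state of the hydrogen shift places the diene terminus cis to the carbonyl oxygen as the ring closure requires. The selectivity needed is between the two carbons ortho to O1: the meta formyl group favours its neighbouring carbon and the meta alkoxy donor on C7 favours its para carbon, and both are C4a, whose dienone is also stabilised as a vinylogous ester, so rearrangement to C8 should be minor. The gem-dimethyl group lowers the barrier of the [3,3] step, so the cascade should run at 140 °C, below the temperature at which the aryl prenyl ether itself rearranges.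

**Step 4**
Reactants: 9 2,2-dimethyl-7-(3-methylbut-2-enyloxy)-2H-chromene-5-carbaldehyde
Product: 10 5-ethenyl-2,2-dimethyl-7-(3-methylbut-2-enyloxy)-2H-chromene
Conditions: Ph3PCH3Br (1.5 equiv), KOtBu (1.4 equiv), THF, 0 °C → rt
Reagents that add atoms: methyltriphenylphosphonium bromide, C[P+](c1ccccc1)(c1ccccc1)c1ccccc1.[Br-]
Why: Wittig methylenation of an aryl aldehyde with the non-stabilised ylide is reliable, and neither the chromene nor the prenyl ether reacts with the ylide.

**Step 5**
Reactants: 11 4-bromophenol
Product: 12 (4-bromophenoxy)(tert-butyl)dimethylsilane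
Conditions: TBSCl (1.1 equiv), imidazole (2.0 equiv), DMF, rt
Reagents that add atoms: tert-butyldimethylsilyl chloride, CC(C)(C)[Si](C)(C)Cl
Why: Imidazole-promoted O-silylation masks the phenol so that the aryl bromide enters oxidative addition as a neutral, not a phenoxide, partner.

**Step 6**
Reactants: 10 5-ethenyl-2,2-dimethyl-7-(3-methylbut-2-enyloxy)-2H-chromene; 12 (4-bromophenoxy)(tert-butyl)dimethylsilane
Product: 14 tert-butyl{4-[2-(2,2-dimethyl-7-(3-methylbut-2-enyloxy)-2H-chromen-5-yl)ethyl]phenoxy}dimethylsilane, via alkylborane 13 (not isolated)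
Conditions: 9-BBN (1.1 equiv, 0.5 M in THF), 0 °C → rt; then 12 (1.2 equiv), Pd(OAc)2 (3 mol%), SPhos (6 mol%), K3PO4·H2O (3 equiv), THF, 60 °C, degassed
Reagents that add atoms: none
Why: 9-BBN should hydroborate the terminal vinyl group anti-Markovnikov much faster than the hindered cis-disubstituted chromene alkene or the trisubstituted prenyl alkene, and the resulting B-alkyl borane should undergo B-alkyl Suzuki–Miyaura coupling with the aryl bromide, oxidative addition of zerovalent palladium to Ar–Br being far faster than ionisation of the prenyl aryl ether.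

**Step 7**
Reactants: 14 tert-butyl{4-[2-(2,2-dimethyl-7-(3-methylbut-2-enyloxy)-2H-chromen-5-yl)ethyl]phenoxy}dimethylsilane
Product: 15 4-{2-[2,2-dimethyl-7-(3-methylbut-2-enyloxy)-2H-chromen-5-yl]ethyl}phenol
Conditions: TBAF (1.1 equiv), THF, 0 °C; then H2O
Reagents that add atoms: none
Why: Fluoride-mediated cleavage of the aryl silyl ether is fast and non-acidic, so the acid-sensitive prenyl ether and 2H-chromene should survive.

**Compound list**
1 | 3,5-dihydroxybenzaldehyde | O=Cc1cc(O)cc(O)c1 | starting material
2 | 1-bromo-3-methylbut-2-ene (prenyl bromide) | CC(C)=CCBr | starting material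
3 | 3-hydroxy-5-(3-methylbut-2-enyloxy)benzaldehyde | CC(C)=CCOc1cc(O)cc(C=O)c1 | intermediate
4 | 3-chloro-3-methylbut-1-yne | C#CC(C)(C)Cl | starting material
5 | 3-(2-methylbut-3-yn-2-yloxy)-5-(3-methylbut-2-enyloxy)benzaldehyde | C#CC(C)(C)Oc1cc(C=O)cc(OCC=C(C)C)c1 | intermediate
6 | 6-(3-methylbuta-1,2-dien-1-yl)-3-(3-methylbut-2-enyloxy)-5-oxocyclohexa-1,3-diene-1-carbaldehyde (racemic, not isolated) | O=C1C=C(OCC=C(C)C)C=C(C=O)C1C=C=C(C)C | intermediate
7 | 3-hydroxy-2-(3-methylbuta-1,2-dien-1-yl)-5-(3-methylbut-2-enyloxy)benzaldehyde (not isolated) | CC(C)=C=Cc1c(O)cc(OCC=C(C)C)cc1C=O | intermediate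
8 | (6Z)-6-(3-methylbut-2-en-1-ylidene)-3-(3-methylbut-2-enyloxy)-5-oxocyclohexa-1,3-diene-1-carbaldehyde (not isolated) | O=C1C=C(OCC=C(C)C)C=C(C=O)/C1=C/C=C(C)C | intermediate
9 | 2,2-dimethyl-7-(3-methylbut-2-enyloxy)-2H-chromene-5-carbaldehyde | CC(C)=CCOc1cc(C=O)c2C=CC(C)(C)Oc2c1 | intermediate
10 | 5-ethenyl-2,2-dimethyl-7-(3-methylbut-2-enyloxy)-2H-chromene | CC(C)=CCOc1cc(C=C)c2C=CC(C)(C)Oc2c1 | intermediate
11 | 4-bromophenol | Oc1ccc(Br)cc1 | starting material
12 | (4-bromophenoxy)(tert-butyl)dimethylsilane | CC(C)(C)[Si](C)(C)Oc1ccc(Br)cc1 | intermediate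
13 | 9-{2-[2,2-dimethyl-7-(3-methylbut-2-enyloxy)-2H-chromen-5-yl]ethyl}-9-borabicyclo[3.3.1]nonane (not isolated) | CC(C)=CCOc1cc(CCB2C3CCCC2CCC3)c2C=CC(C)(C)Oc2c1 | intermediate
14 | tert-butyl{4-[2-(2,2-dimethyl-7-(3-methylbut-2-enyloxy)-2H-chromen-5-yl)ethyl]phenoxy}dimethylsilane | CC(C)=CCOc1cc(CCc2ccc(O[Si](C)(C)C(C)(C)C)cc2)c2C=CC(C)(C)Oc2c1 | intermediate
15 | 4-{2-[2,2-dimethyl-7-(3-methylbut-2-enyloxy)-2H-chromen-5-yl]ethyl}phenol | CC(C)=CCOc1cc(CCc2ccc(O)cc2)c2c(c1)OC(C)(C)C=C2 | target

**Step count**
Total steps: 7. Longest linear sequence: 6 (steps 1, 2, 3, 4, 6, 7); step 5 is a one-step side branch.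

**Steps most likely to fail**

1. Step 3. Two processes may erode it: a competing [3,3] shift toward C8, the carbon between the two ether oxygens, and thermal rearrangement or fragmentation of the prenyl ether during the cascade.
Fallback: the prenyl group is installed after ring B is closed, with a thermally inert silyl ether holding the O7 position. It sets out from 1 and returns at 9. Mono-silylation of 1 (TIPSCl, imidazole, DMF) should give 3-hydroxy-5-(triisopropylsilyloxy)benzaldehyde F1. Copper-catalysed propargylation with 4 as in step 2 should give 3-(2-methylbut-3-yn-2-yloxy)-5-(triisopropylsilyloxy)benzaldehyde F2. The cascade can then be driven harder (N,N-diethylaniline, 180 °C), the silyloxy group keeping the para-directing donor role, to give 2,2-dimethyl-7-(triisopropylsilyloxy)-2H-chromene-5-carbaldehyde F3. TBAF should release 7-hydroxy-2,2-dimethyl-2H-chromene-5-carbaldehyde F4, at which stage any regioisomer can be removed. O-Prenylation of F4 with 2 (K2CO3, DMF) then gives 9.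

2. Step 6. Transmetalation of the B-alkyl borane may be slow, letting β-hydride elimination or protodeboronation take over. The silyl group of 12 may be lost under the basic conditions before it couples. Partial hydroboration of the chromene alkene is a lesser risk.
Fallback: the bridge carbon–aryl bond is made by copper-catalysed Grignard alkylation in place of palladium catalysis. It sets out from alkylborane 13 (made from 10 as in step 6) and returns at 14. Oxidation of 13 (NaBO3·4H2O, THF/H2O, rt) should give 2-[2,2-dimethyl-7-(3-methylbut-2-enyloxy)-2H-chromen-5-yl]ethanol F5. Tosylation (TsCl, pyridine, 0 °C) should give 2-[2,2-dimethyl-7-(3-methylbut-2-enyloxy)-2H-chromen-5-yl]ethyl 4-methylbenzenesulfonate F6. Coupling of F6 with [4-(tert-butyldimethylsilyloxy)phenyl]magnesium bromide F7 (from 12 and Mg in THF) under Li2CuCl4 catalysis (THF, −20 → 0 °C) should give 14.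

3. Step 1. Over-alkylation to the bis-ether and some C-prenylation of the phenoxide make the mono-ether a statistical product and cost material at the start.
Fallback: the second oxygen is introduced by carbon–boron oxidation, so the two oxygens are never equivalent. It sets out from 2, with commercial 3-bromo-5-hydroxybenzaldehyde F8 in place of 1, and returns at 3. O-Prenylation of F8 with 2 (K2CO3, DMF) should give 3-bromo-5-(3-methylbut-2-enyloxy)benzaldehyde F9. Miyaura borylation (bis(pinacolato)diboron, PdCl2(dppf), KOAc, dioxane, 80 °C) should give 3-(3-methylbut-2-enyloxy)-5-(4,4,5,5-tetramethyl-1,3,2-dioxaborolan-2-yl)benzaldehyde F10. Mild oxidation (NaBO3·4H2O, THF/H2O, rt) should give phenol 3.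

**Further compounds**
F1 | step 3 | 3-hydroxy-5-(triisopropylsilyloxy)benzaldehyde | CC(C)[Si](Oc1cc(O)cc(C=O)c1)(C(C)C)C(C)C
F2 | step 3 | 3-(2-methylbut-3-yn-2-yloxy)-5-(triisopropylsilyloxy)benzaldehyde | C#CC(C)(C)Oc1cc(C=O)cc(O[Si](C(C)C)(C(C)C)C(C)C)c1
F3 | step 3 | 2,2-dimethyl-7-(triisopropylsilyloxy)-2H-chromene-5-carbaldehyde | CC(C)[Si](Oc1cc(C=O)c2C=CC(C)(C)Oc2c1)(C(C)C)C(C)C
F4 | step 3 | 7-hydroxy-2,2-dimethyl-2H-chromene-5-carbaldehyde | O=Cc1cc(O)cc2OC(C)(C)C=Cc12
F5 | step 6 | 2-[2,2-dimethyl-7-(3-methylbut-2-enyloxy)-2H-chromen-5-yl]ethanol | CC(C)=CCOc1cc(CCO)c2C=CC(C)(C)Oc2c1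
F6 | step 6 | 2-[2,2-dimethyl-7-(3-methylbut-2-enyloxy)-2H-chromen-5-yl]ethyl 4-methylbenzenesulfonate | CC(C)=CCOc1cc(CCOS(=O)(=O)c2ccc(C)cc2)c2C=CC(C)(C)Oc2c1
F7 | step 6 | [4-(tert-butyldimethylsilyloxy)phenyl]magnesium bromide | CC(C)(C)[Si](C)(C)Oc1ccc([Mg]Br)cc1
F8 | step 1 | 3-bromo-5-hydroxybenzaldehyde | O=Cc1cc(O)cc(Br)c1
F9 | step 1 | 3-bromo-5-(3-methylbut-2-enyloxy)benzaldehyde | CC(C)=CCOc1cc(Br)cc(C=O)c1
F10 | step 1 | 3-(3-methylbut-2-enyloxy)-5-(4,4,5,5-tetramethyl-1,3,2-dioxaborolan-2-yl)benzaldehyde | CC(C)=CCOc1cc(C=O)cc(B2OC(C)(C)C(C)(C)O2)c1
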